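The data are simulated with made-up constants, and the scatter is random.

Slowness is what you should doubt first: in the blue run the target does not linger. It falls from 4.9% at 0.833 h to 2.0% at 1.50 h, while side product B climbs from 7.4% to 11.6%.

in all of them: fresh partner 26.4 mM
- teal: substrate 24 mM; coupling partner 36 mM; temperature 30 °C; run made earlier
- green: substrate 16 mM; coupling partner 36 mM; temperature 41 °C; run made earlier
- blue: substrate 36 mM; coupling partner 36 mM; temperature 30 °C; run made earlier
- Friday's: substrate 24 mM; coupling partner 36.0 mM; everything together at the start at 15 °C, warmed to 35 °C at 1.5 h; time 2.5 h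
- Wednesday's: substrate 24 mM (fed, over 1.5 h); coupling partner 36.0 mM; the addition at 15 °C, then warmed to 35 °C; the feed brings no volume worth counting; time 2.5 h
- Sunday's: substrate 24 mM; coupling partner 36.0 mM; temperature 35 °C; everything together at the start; time 2.5 h
- Monday's: substrate 24 mM; coupling partner 36.0 mM (fed, over 1.5 h); temperature 35 °C; all else is in the flask from the start; the feed brings no volume worth counting; time 2.5 h

teal run (percent of the substrate charged)

| time / min | target / % | side product B / % |
|---|---|---|
| 15.0 | 4.5 | 0.2 |
| 30.0 | 8.8 | 2.4 |
| 50.0 | 11.5 | 4.2 |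
| 60.0 | 12.2 | 5.4 |
| 80.0 | 12.2 | 6.9 |
| 90.0 | 11.6 | 8.2 |

green run (percent of the substrate charged)

| time / h | target / % | side product B / % |
|---|---|---|
| 0.417 | 12.0 | 2.5 |
| 0.833 | 13.3 | 4.3 |
| 1.33 | 13.5 | 5.7 |
| 1.50 | 12.7 | 5.3 |
| 2.00 | 12.8 | 6.5 |
| 2.50 | 11.8 | 7.3 |

blue run (percent of the substrate charged)

| time / h | target / % | side product B / % |
|---|---|---|
| 0.417 | 2.9 | 2.4 |
| 0.833 | 4.9 | 7.4 |
| 1.33 | 2.3 | 10.7 |
| 1.50 | 2.0 | 11.6 |
| 2.00 | 1.0 | 13.7 |
| 2.50 | 1.2 | 14.5 |

(each reading ± 0.5 percentage points)

- the best flask by share of target in target plus side product B; "all alike" if 1.5 percentage points covers them all (Friday's / Wednesday's / Sunday's / Monday's / all alike)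
- share of target in target plus side product B at the end, Friday's
- share of target in target plus side product B at the end, Wednesday's
- share of target in target plus side product B at the end, Sunday's
- share of target in target plus side product B at the end, Monday's

- in percentages every species weighs as the substrate in it: one side product B counts as two
- the numbers in the tables scatter with a standard deviation of 0.5 percentage points

So take the blue fall as a reading: 1.34 h⁻¹. Call this the drain, the net fractional loss of target per hour. The green run, hotter at 41 °C but charged with 16 mM of substrate, loses target far more slowly than blue, at 0.115 h⁻¹.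

I therefore read the drain as pseudo-first-order in target, scaling with the c(substrate) standing beside it and not with the charge, for the blue drain is 11.7 times the green one while the charges differ by a factor of 2.25. Blue's c(substrate) during the fall is unread, but it stands below the 36 mM charged, so the drain divided by that charge is a floor on the drain per mM of substrate. At a standing 24 mM and blue's 30 °C, that floor gives a half-life of at most 0.774 h, shorter than the 2.5 h of the flasks.

So watch the substrate left when the flask is warm. Friday's has its whole charge in the cold from the start, whereas Wednesday's last substrate arrives just as warming begins. My reckoning therefore puts Friday's first.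

The forecast differs: Wednesday's, with 57% for Friday's, 61% for Wednesday's, 40% for Sunday's and 45% for Monday's. Its ground: “Wednesday's also keeps substrate low during the hold, so it should be slightly best”.

The flasks give Friday's as best: 67.2% for Friday's, 25.5% for Wednesday's, 30.1% for Sunday's and 34.8% for Monday's.

    substrate → decomposition product (k = 4.92 × 10⁻⁷ s⁻¹, Ea = 112 kJ mol⁻¹)
    substrate + coupling partner → open intermediate (k = 0.190 L mol⁻¹ s⁻¹, Ea = 45.0 kJ mol⁻¹)
    open intermediate + second intermediate → target (k = 0.0206 L mol⁻¹ s⁻¹, Ea = 58.0 kJ mol⁻¹)
    substrate + target → side product B (k = 0.0466 L mol⁻¹ s⁻¹, Ea = 56.0 kJ mol⁻¹)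
    second intermediate → side product A (k = 0.00128 s⁻¹, Ea = 95.0 kJ mol⁻¹)
    coupling partner + fresh partner → second intermediate (k = 0.0770 L mol⁻¹ s⁻¹, Ea = 63.0 kJ mol⁻¹)
    (constants at 35 °C)

Now cut the coupling partner in Friday's recipe to 9.0 mM. Friday's itself ends with 3.34% of its substrate, so the floor from blue gives a drain of at least 0.0298 h⁻¹. The neighbour flask ends with 70.0%, which gives at least 0.625 h⁻¹, a factor of 21.0 higher. Both figures carry blue's 30 °C, so trust the factor rather than the values. The neighbour flask holds 0.0893% of target beside 2.44% of side product B, a share of 3.53%.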